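Everything rests on a temporary C2–C7 bond. In the 1,2-dioxane the propanoate carbon C2 (on C3) and the chain carbon C7 (on C6) lie on the same face, so joining them converts the ring into a 2,3-dioxabicyclo[2.2.2]octane in which that cis relationship is built in. The bicycle arises in one operation by [4+2] addition of singlet oxygen to a cyclohexadiene: O1–C6 and O2–C3 form together, the dioxene ring closes and both ring stereocentres are set. The precursor is the acetonide of (1R,2S)-3-methylcyclohexa-3,5-diene-1,2-diol, made enzymatically from 4-iodotoluene. Glycol cleavage later frees C2 and C7 as sterically different formyl groups.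

Key step: step 4

Remark: atoms are numbered as in the target (C1 carboxyl carbon, C2 its α-carbon, C3 and C6 the ring carbons, O2 on C3, O1 on C6, C4/C5 the ring CH2 groups, C7 and C8 the first chain carbons). The target is (2S,3S,6S); diene 5 and the anti adduct 6 as drawn map onto 3S,6S, whereas the diol from toluene itself would give the mirror-image ring.

**Step 1**
Reactants: 1 4-iodotoluene
Product: 2 (1S,2S)-3-iodo-6-methylcyclohexa-3,5-diene-1,2-diol
Conditions: whole cells expressing toluene dioxygenase (P. putida UV4 or E. coli JM109(pDTG601), IPTG), air, glucose, phosphate buffer pH 7.2, 30 °C; EtOAc extraction, recrystallisation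
Reagents that add atoms: dioxygen, O=O
Why: Enzymatic arene cis-dihydroxylation by toluene dioxygenase should deliver both oxygens from one face to the 2,3-bond next to the larger iodine substituent, so the enzyme sets both carbinol centres and the methyl group sits on the far diene terminus, which gives the series opposite to that from toluene (enantiomeric purity to be assayed and raised by recrystallisation if required).

**Step 2**
Reactants: 2 (1S,2S)-3-iodo-6-methylcyclohexa-3,5-diene-1,2-diol
Product: 3 (1R,2S)-3-methylcyclohexa-3,5-diene-1,2-diol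
Conditions: H2 (1 atm), 3% Pd/C, NaOAc·3H2O, MeOH, 20 °C, stopped after one equivalent
Reagents that add atoms: none
Why: Catalytic hydrogenolysis of the vinylic C–I bond, buffered with acetate and stopped early, should outrun hydrogenation of the diene and touches no stereocentre (the descriptors change only because iodine is replaced by hydrogen).

**Step 3**
Reactants: 3 (1R,2S)-3-methylcyclohexa-3,5-diene-1,2-diol; 4 2,2-dimethoxypropane
Product: 5 (3aS,7aR)-2,2,4-trimethyl-3a,7a-dihydro-1,3-benzodioxole
Conditions: TsOH·H2O (2 mol%), acetone, 0 °C, 30 min; Et3N quench; used at once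
Reagents that add atoms: none
Why: Acid-catalysed transacetalisation ties the cis-diol into a dioxolane without touching the stereocentres, and the short cold reaction and immediate use guard against aromatisation and Diels–Alder dimerisation of the diene.

**Step 4**
Reactants: 5 (3aS,7aR)-2,2,4-trimethyl-3a,7a-dihydro-1,3-benzodioxole
Product: 6 (1R,4S,7R,8S)-1-methyl-2,3-dioxabicyclo[2.2.2]oct-5-ene-7,8-diol acetonide (O–O bridge anti to the dioxolane)
Conditions: O2, tetraphenylporphyrin (1 mol%), CH2Cl2, visible light, −30 °C; kept cold and reduced without delay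
Reagents that add atoms: singlet oxygen (from dioxygen), O=O
Why: Photosensitised singlet oxygen acts as the 2π partner and adds in a concerted, suprafacial [4+2] cycloaddition to the s-cis diene held in the six-membered ring, the established behaviour of arene cis-dihydrodiol acetonides. The 3,6-dihydro-1,2-dioxine ring is closed intermolecularly by this cycloaddition, O1–C6 and O2–C3 forming together, so the carbocycle becomes a 2,3-dioxabicyclo[2.2.2]octene. C6 (the methyl-bearing bridgehead) and C3 are both fixed by the face of attack, which is the face opposite the dioxolane on C7/C2, itself set by the enzyme in step 1. The step needs π-facial selectivity, which the two acetonide oxygens on the sp3 bridge supply by shielding one face. It also needs chemoselectivity over the ene reaction at the allylic methyl group, which should hold because the locked cisoid diene reacts much faster and no isolated trisubstituted alkene is present yet. Since one O–O unit bridges both termini from the same side, C2 and C7 must end up cis on the future dioxane.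

**Step 5**
Reactants: 6 (1R,4S,7R,8S)-1-methyl-2,3-dioxabicyclo[2.2.2]oct-5-ene-7,8-diol acetonide
Product: 7 (1R,4S,7R,8S)-1-methyl-2,3-dioxabicyclo[2.2.2]octane-7,8-diol acetonide
Conditions: KO2CN=NCO2K (excess), AcOH, MeOH/CH2Cl2, −30 → 0 °C
Reagents that add atoms: none
Why: Diimide reduction transfers H2 concertedly to the strained C4=C5 bond and leaves the O–O bond alone, the acidic medium also avoiding Kornblum–DeLaMare opening at the bridgehead C3–H, and no stereocentre is created.

**Step 6**
Reactants: 7 (1R,4S,7R,8S)-1-methyl-2,3-dioxabicyclo[2.2.2]octane-7,8-diol acetonide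
Product: 9 (3R,6S)-3-methyl-1,2-dioxane-3,6-dicarbaldehyde, via peroxy diol 8 (not isolated)
Conditions: Amberlyst-15 (H+), THF/H2O, 40 °C; filter; then NaIO4 (1.3 equiv), 0 °C; NaCl saturation, CH2Cl2 extraction, azeotropic drying, used at once
Reagents that add atoms: none
Why: Acetal hydrolysis followed by periodate glycol cleavage of the rigid cis-diol breaks the temporary C2–C7 bond under neutral conditions, so C3 and C6 keep their configuration and the two formyl groups emerge cis on the 1,2-dioxane.

**Step 7**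
Reactants: 9 (3R,6S)-3-methyl-1,2-dioxane-3,6-dicarbaldehyde
Product: 10 (3R,6S)-6-(1-hydroxyethyl)-3-methyl-1,2-dioxane-3-carbaldehyde (both carbinol epimers; partly as the bridged lactol)
Conditions: MeTi(OiPr)3 (1.1 equiv), THF, −50 → −20 °C; aq NH4Cl
Reagents that add atoms: methyltitanium triisopropoxide, C[Ti](OC(C)C)(OC(C)C)OC(C)C
Why: Chemoselective carbonyl addition of the bulky, non-basic methyltitanium reagent should occur at the formyl group on the tertiary C3 and not at the neopentyl-type one on the quaternary C6, without enolisation at C3–H, and the new carbinol centre may form unselectively because step 12 oxidises it.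

**Step 8**
Reactants: 10 (3R,6S)-6-(1-hydroxyethyl)-3-methyl-1,2-dioxane-3-carbaldehyde
Product: 11 1-[(3S,6R)-6-ethenyl-6-methyl-1,2-dioxan-3-yl]ethan-1-ol (both carbinol epimers)
Conditions: Ph3PCH3Br (3.0 equiv), n-BuLi (2.9 equiv), THF, 0 °C; 10, −78 → 0 °C
Reagents that add atoms: methyltriphenylphosphonium bromide, C[P+](c1ccccc1)(c1ccccc1)c1ccccc1.[Br-]
Why: Wittig methylenation of the non-enolisable C7 aldehyde (freed from any lactol by the excess ylide) gives the vinyl group, the low temperature keeping the lithium alkoxide next to the peroxide from fragmenting, and no stereocentre is affected.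

**Step 9**
Reactants: 12 1-(trimethylsilyl)propyne; 13 geranyl bromide
Product: 16 (5E)-6,10-dimethylundeca-5,9-dien-1-yne, via silylpropargyllithium 14 (not isolated), via silyl enyne 15 (not isolated)
Conditions: 12, n-BuLi, THF, −78 → −20 °C; 13, −78 → 0 °C; then K2CO3 (cat.), MeOH, 20 °C
Reagents that add atoms: none
Why: SN2 alkylation of the silyl-stabilised propargylic lithium reagent at the primary allylic bromide keeps the E alkene, and methanolysis of the alkynylsilane then frees the terminal alkyne.

**Step 10**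
Reactants: 16 (5E)-6,10-dimethylundeca-5,9-dien-1-yne
Product: 18 (1E,5E)-1-iodo-2,6,10-trimethylundeca-1,5,9-triene, via alkenylalane 17 (not isolated)
Conditions: Me3Al (2 equiv), Cp2ZrCl2 (0.25 equiv), CH2Cl2, 0 → 20 °C; then I2, THF, −30 °C
Reagents that add atoms: trimethylaluminium, C[Al](C)C; iodine, II
Why: Negishi zirconium-catalysed carboalumination adds methyl and aluminium syn across the terminal alkyne with methyl on the internal carbon, and iodinolysis of the C–Al bond with retention gives the (E)-iodoalkene.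

**Step 11**
Reactants: 11 1-[(3S,6R)-6-ethenyl-6-methyl-1,2-dioxan-3-yl]ethan-1-ol; 18 (1E,5E)-1-iodo-2,6,10-trimethylundeca-1,5,9-triene
Product: 20 1-[(3S,6S)-6-methyl-6-[(3E,7E)-4,8,12-trimethyltrideca-3,7,11-trien-1-yl]-1,2-dioxan-3-yl]ethan-1-ol (both carbinol epimers), via C8 alkylborane 19 (not isolated)
Conditions: 9-BBN-H (2.2 equiv), THF, 0 → 20 °C; then 18 (1.1 equiv), PdCl2(dppf) (5 mol%), AsPh3 (10 mol%), 3 M aq K3PO4, DMF, 20 °C
Reagents that add atoms: none
Why: Anti-Markovnikov hydroboration of the vinyl group puts boron on C8 (a second equivalent is taken up by the hydroxyl and released in the aqueous medium), and B-alkyl Suzuki–Miyaura coupling forms C8–C9 with retention of the E geometry under mild conditions that a dialkyl peroxide is expected to survive (C6 changes from R to S by CIP priority only).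

**Step 12**
Reactants: 20 1-[(3S,6S)-6-methyl-6-[(3E,7E)-4,8,12-trimethyltrideca-3,7,11-trien-1-yl]-1,2-dioxan-3-yl]ethan-1-ol
Product: 21 1-[(3S,6S)-6-methyl-6-[(3E,7E)-4,8,12-trimethyltrideca-3,7,11-trien-1-yl]-1,2-dioxan-3-yl]ethan-1-one
Conditions: Dess–Martin periodinane (1.3 equiv), CH2Cl2, 0 → 20 °C
Reagents that add atoms: none
Why: Dess–Martin oxidation merges both carbinol epimers into one methyl ketone under non-basic conditions that spare the trisubstituted alkenes, the peroxide and the base-sensitive C3–H.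

**Step 13**
Reactants: 21 1-[(3S,6S)-6-methyl-6-[(3E,7E)-4,8,12-trimethyltrideca-3,7,11-trien-1-yl]-1,2-dioxan-3-yl]ethan-1-one
Product: 23 (3S,6S)-3-methyl-6-(prop-1-en-2-yl)-3-[(3E,7E)-4,8,12-trimethyltrideca-3,7,11-trien-1-yl]-1,2-dioxane, via hydroxysilane 22 (not isolated)
Conditions: Me3SiCH2MgCl (2 equiv), CeCl3 (2 equiv), THF, −78 °C; aq NH4Cl; then crude 22, 48% aq HF, MeCN, 0 °C
Reagents that add atoms: (trimethylsilyl)methylmagnesium chloride, C[Si](C)(C)C[Mg]Cl
Why: Peterson olefination through the weakly basic organocerium reagent adds to the α-peroxy ketone without deprotonating C3–H (which would open the peroxide in a Kornblum–DeLaMare manner), and acid-promoted anti elimination of the tertiary β-hydroxysilane gives the isopropenyl group with C3 untouched.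

**Step 14**
Reactants: 23 (3S,6S)-3-methyl-6-(prop-1-en-2-yl)-3-[(3E,7E)-4,8,12-trimethyltrideca-3,7,11-trien-1-yl]-1,2-dioxane
Product: 25 (2R)-2-[(3S,6S)-6-methyl-6-[(3E,7E)-4,8,12-trimethyltrideca-3,7,11-trien-1-yl]-1,2-dioxan-3-yl]propan-1-ol, via C1 alkylborane 24 (not isolated)
Conditions: 9-BBN-H (1.5 equiv), THF, 0 → 20 °C; then NaBO3·4H2O, THF/H2O, 20 °C
Reagents that add atoms: sodium perborate, [Na+].[O-]OB=O
Why: Substrate-controlled hydroboration–oxidation with 9-BBN should pick the 1,1-disubstituted alkene over the three trisubstituted ones and, as with acyclic 1,1-disubstituted allylic ethers, place the C2 methyl anti to the allylic C3–O2 bond, which is the configuration of the target at C2 (R here, S in the acid, by CIP priority only), before perborate replaces boron by hydroxyl with retention.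

**Step 15**
Reactants: 25 (2R)-2-[(3S,6S)-6-methyl-6-[(3E,7E)-4,8,12-trimethyltrideca-3,7,11-trien-1-yl]-1,2-dioxan-3-yl]propan-1-ol
Product: 27 (2S)-2-[(3S,6S)-6-methyl-6-[(3E,7E)-4,8,12-trimethyltrideca-3,7,11-trien-1-yl]-1,2-dioxan-3-yl]propanoic acid, via aldehyde 26 (not isolated)
Conditions: TEMPO (20 mol%), PhI(OAc)2 (2.5 equiv), MeCN/pH 7 buffer (1:1), 0 → 20 °C
Reagents that add atoms: water, O
Why: Oxoammonium (TEMPO/PhI(OAc)2) oxidation takes the primary alcohol through the aldehyde hydrate to the acid under near-neutral conditions that avoid enolisation at C2 (hence epimerisation or β-elimination of the peroxide) and leave the alkenes and the O–O bond intact.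

**Compound list**

1 | 4-iodotoluene | Cc1ccc(I)cc1 | starting material
2 | (1S,2S)-3-iodo-6-methylcyclohexa-3,5-diene-1,2-diol | IC1=CC=C(C)[C@H](O)[C@@H]1O | intermediate
3 | (1R,2S)-3-methylcyclohexa-3,5-diene-1,2-diol | CC1=CC=C[C@@H](O)[C@H]1O | intermediate
4 | 2,2-dimethoxypropane | COC(C)(C)OC | starting material
5 | (3aS,7aR)-2,2,4-trimethyl-3a,7a-dihydro-1,3-benzodioxole (diene acetonide) | CC1=CC=C[C@H]2OC(C)(C)O[C@@H]12 | intermediate
6 | (1R,4S,7R,8S)-1-methyl-2,3-dioxabicyclo[2.2.2]oct-5-ene-7,8-diol acetonide, O–O bridge anti to the dioxolane | C[C@]12C=C[C@H](OO1)[C@H]1OC(C)(C)O[C@H]12 | intermediate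
7 | (1R,4S,7R,8S)-1-methyl-2,3-dioxabicyclo[2.2.2]octane-7,8-diol acetonide | C[C@]12CC[C@H](OO1)[C@H]1OC(C)(C)O[C@H]12 | intermediate
8 | (1R,4S,7R,8S)-1-methyl-2,3-dioxabicyclo[2.2.2]octane-7,8-diol | C[C@]12CC[C@H](OO1)[C@@H](O)[C@H]2O | intermediate
9 | (3R,6S)-3-methyl-1,2-dioxane-3,6-dicarbaldehyde (formyl groups cis) | C[C@]1(C=O)CC[C@@H](C=O)OO1 | intermediate
10 | (3R,6S)-6-(1-hydroxyethyl)-3-methyl-1,2-dioxane-3-carbaldehyde, both carbinol epimers | C[C@]1(C=O)CC[C@@H](C(C)O)OO1 | intermediate
11 | 1-[(3S,6R)-6-ethenyl-6-methyl-1,2-dioxan-3-yl]ethan-1-ol, both carbinol epimers | C[C@]1(C=C)CC[C@@H](C(C)O)OO1 | intermediate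
12 | 1-(trimethylsilyl)propyne | CC#C[Si](C)(C)C | starting material
13 | geranyl bromide | CC(C)=CCC/C(C)=C/CBr | starting material
14 | [3-(trimethylsilyl)prop-2-yn-1-yl]lithium | [Li]CC#C[Si](C)(C)C | intermediate
15 | [(5E)-6,10-dimethylundeca-5,9-dien-1-yn-1-yl]trimethylsilane | CC(C)=CCC/C(C)=C/CCC#C[Si](C)(C)C | intermediate
16 | (5E)-6,10-dimethylundeca-5,9-dien-1-yne | CC(C)=CCC/C(C)=C/CCC#C | intermediate
17 | dimethyl[(1E,5E)-2,6,10-trimethylundeca-1,5,9-trien-1-yl]alane | CC(C)=CCC/C(C)=C/CC/C(C)=C/[Al](C)C | intermediate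
18 | (1E,5E)-1-iodo-2,6,10-trimethylundeca-1,5,9-triene | CC(C)=CCC/C(C)=C/CC/C(C)=C/I | intermediate
19 | 1-[(3S,6S)-6-[2-(9-borabicyclo[3.3.1]nonan-9-yl)ethyl]-6-methyl-1,2-dioxan-3-yl]ethan-1-ol, both carbinol epimers (hydroxyl drawn free) | C[C@]1(CCB2C3CCCC2CCC3)CC[C@@H](C(C)O)OO1 | intermediate
20 | 1-[(3S,6S)-6-methyl-6-[(3E,7E)-4,8,12-trimethyltrideca-3,7,11-trien-1-yl]-1,2-dioxan-3-yl]ethan-1-ol, both carbinol epimers | CC(C)=CCC/C(C)=C/CC/C(C)=C/CC[C@@]1(C)CC[C@@H](C(C)O)OO1 | intermediate
21 | 1-[(3S,6S)-6-methyl-6-[(3E,7E)-4,8,12-trimethyltrideca-3,7,11-trien-1-yl]-1,2-dioxan-3-yl]ethan-1-one | CC(C)=CCC/C(C)=C/CC/C(C)=C/CC[C@@]1(C)CC[C@@H](C(C)=O)OO1 | intermediate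
22 | 2-[(3S,6S)-6-methyl-6-[(3E,7E)-4,8,12-trimethyltrideca-3,7,11-trien-1-yl]-1,2-dioxan-3-yl]-1-(trimethylsilyl)propan-2-ol, both carbinol epimers | CC(C)=CCC/C(C)=C/CC/C(C)=C/CC[C@@]1(C)CC[C@@H](C(C)(O)C[Si](C)(C)C)OO1 | intermediate
23 | (3S,6S)-3-methyl-6-(prop-1-en-2-yl)-3-[(3E,7E)-4,8,12-trimethyltrideca-3,7,11-trien-1-yl]-1,2-dioxane | CC(C)=CCC/C(C)=C/CC/C(C)=C/CC[C@@]1(C)CC[C@@H](C(C)=C)OO1 | intermediate
24 | 9-[(2R)-2-[(3S,6S)-6-methyl-6-[(3E,7E)-4,8,12-trimethyltrideca-3,7,11-trien-1-yl]-1,2-dioxan-3-yl]propyl]-9-borabicyclo[3.3.1]nonane | CC(C)=CCC/C(C)=C/CC/C(C)=C/CC[C@@]1(C)CC[C@@H]([C@H](C)CB2C3CCCC2CCC3)OO1 | intermediate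
25 | (2R)-2-[(3S,6S)-6-methyl-6-[(3E,7E)-4,8,12-trimethyltrideca-3,7,11-trien-1-yl]-1,2-dioxan-3-yl]propan-1-ol | CC(C)=CCC/C(C)=C/CC/C(C)=C/CC[C@@]1(C)CC[C@@H]([C@H](C)CO)OO1 | intermediate
26 | (2S)-2-[(3S,6S)-6-methyl-6-[(3E,7E)-4,8,12-trimethyltrideca-3,7,11-trien-1-yl]-1,2-dioxan-3-yl]propanal | CC(C)=CCC/C(C)=C/CC/C(C)=C/CC[C@@]1(C)CC[C@@H]([C@H](C)C=O)OO1 | intermediate
27 | (2S)-2-[(3S,6S)-6-methyl-6-[(3E,7E)-4,8,12-trimethyltrideca-3,7,11-trien-1-yl]-1,2-dioxan-3-yl]propanoic acid | CC(C)=CCC/C(C)=C/CC/C(C)=C/CC[C@@]1(C)CC[C@@H]([C@H](C)C(=O)O)OO1 | target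

Total step count: 15. Longest linear sequence: 13 (steps 1–8 and 11–15; steps 9–10 make the side-chain fragment).

**Steps most likely to fail**

Step 7. The reagent may fail to tell the two formyl groups apart, adding to the C6 formyl group or to both. The fallback leaves the route at 9 and returns at 11, separating the two carbons as alcohols instead. NaBH4 (MeOH, −20 °C) would reduce 9 to the bis(hydroxymethyl)dioxane F1. TBDPSCl/imidazole (CH2Cl2, −20 °C) should silylate only the non-neopentyl hydroxymethyl group on C3, giving the monosilyl ether F2. Dess–Martin oxidation of the remaining neopentyl alcohol would give the C7 aldehyde F3, and Wittig methylenation the vinyl silyl ether F4. HF·pyridine would free the primary alcohol F5, Dess–Martin oxidation would give the now unique aldehyde F6, and MeMgBr at −78 °C would convert it into 11.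

Step 11. The O–O bond may be cleaved reductively by palladium(0)/phosphine or by the borane, or the γ-quaternary alkylborane may transmetalate too slowly and be lost by protodeboronation. The fallback leaves at 10 and returns at 20 without palladium or boron. Commercial (2E,6E)-farnesyl bromide and PPh3 would give the farnesyltriphenylphosphonium bromide F7. Its ylide (n-BuLi, THF, −78 °C) would undergo Wittig reaction with the C7 formyl group of 10 to give the conjugated dienyl carbinol F8 (C7=C8 as an E/Z mixture, 9E retained). Diimide (potassium azodicarboxylate, AcOH) is then expected to saturate the only disubstituted alkene, C7=C8, ahead of the trisubstituted ones, giving 20.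

Step 14. The borane may add to the wrong face, or to both faces, of the isopropenyl group, giving the C2 epimer. The fallback sets out from 23 and returns at 25, replacing substrate control by reagent control. Asymmetric hydroboration with the matched enantiomer of diisopinocampheylborane (from α-pinene and BH3·SMe2, THF, −25 °C) would give the B-alkyldiisopinocampheylborane F9, which perborate oxidises to 25. Any remaining C2 epimer would be removed by chromatography at 25.

**Further compounds**

F1 | step 7 | [(3R,6S)-3-methyl-1,2-dioxane-3,6-diyl]dimethanol | C[C@]1(CO)CC[C@@H](CO)OO1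
F2 | step 7 | [(3R,6S)-6-[[tert-butyl(diphenyl)silyl]oxymethyl]-3-methyl-1,2-dioxan-3-yl]methanol | C[C@]1(CO)CC[C@@H](CO[Si](c2ccccc2)(c2ccccc2)C(C)(C)C)OO1
F3 | step 7 | (3R,6S)-6-[[tert-butyl(diphenyl)silyl]oxymethyl]-3-methyl-1,2-dioxane-3-carbaldehyde | C[C@]1(C=O)CC[C@@H](CO[Si](c2ccccc2)(c2ccccc2)C(C)(C)C)OO1
F4 | step 7 | tert-butyl[[(3S,6R)-6-ethenyl-6-methyl-1,2-dioxan-3-yl]methoxy]diphenylsilane | C[C@]1(C=C)CC[C@@H](CO[Si](c2ccccc2)(c2ccccc2)C(C)(C)C)OO1
F5 | step 7 | [(3S,6R)-6-ethenyl-6-methyl-1,2-dioxan-3-yl]methanol | C[C@]1(C=C)CC[C@@H](CO)OO1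
F6 | step 7 | (3S,6R)-6-ethenyl-6-methyl-1,2-dioxane-3-carbaldehyde | C[C@]1(C=C)CC[C@@H](C=O)OO1
F7 | step 11 | (2E,6E)-farnesyltriphenylphosphonium bromide | CC(C)=CCC/C(C)=C/CC/C(C)=C/C[P+](c1ccccc1)(c1ccccc1)c1ccccc1.[Br-]
F8 | step 11 | 1-[(3S,6R)-6-methyl-6-[(3E,7E)-4,8,12-trimethyltrideca-1,3,7,11-tetraen-1-yl]-1,2-dioxan-3-yl]ethan-1-ol (1E/1Z mixture, both carbinol epimers) | CC(C)=CCC/C(C)=C/CC/C(C)=C/C=C[C@@]1(C)CC[C@@H](C(C)O)OO1
F9 | step 14 | [(2R)-2-[(3S,6S)-6-methyl-6-[(3E,7E)-4,8,12-trimethyltrideca-3,7,11-trien-1-yl]-1,2-dioxan-3-yl]propyl]diisopinocampheylborane (isopinocampheyl configuration as in the α-pinene enantiomer chosen) | CC(C)=CCC/C(C)=C/CC/C(C)=C/CC[C@@]1(C)CC[C@@H]([C@H](C)CB(C2CC3CC(C2C)C3(C)C)C2CC3CC(C2C)C3(C)C)OO1
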